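**Retrosynthetic overview**
1. The target comes from its hexa-silyl ether by fluoride desilylation (last step).
2. The trans-3-aroyl-2-aryl-2,3-dihydrobenzofuran comes from a (2R)-2,4-diaryl-2H-chromene by a hypervalent-iodine oxidative ring contraction: the ring A carbon C4a shifts from C4 to C3, C4 becomes the aryl ketone, and C3 is set trans to C2.
3. The 2-arylacryloyl side chain is grown on the chromene before the contraction, from an 8-acetyl group by Pd α-arylation and α-methylenation.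
4. The pyran ring (formed first, later contracted to the furan) comes from gold-catalysed 6-endo hydroarylation of an aryl propargyl ether, itself made by Mitsunobu inversion of an (R)-1,3-diarylpropargyl alcohol with the ring A phenol (sets C2).
5. The ring A phenol comes from resorcinol (silylation, meta C–H borylation/oxidation, ortho-acetylation); the propargyl alcohol comes from a 4-bromophenol-derived aldehyde and a resorcinol-derived arylacetylene by enantioselective alkynylation.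

Assumption: the SMILES is read as the 2,3-trans (2R,3R) isomer; TBS = tert-butyldimethylsilyl, TBSO = tert-butyldimethylsilyloxy.

**Step 1**
Reactants: 1 resorcinol
Product: 2 1,3-bis(TBSO)benzene
Conditions: TBSCl (2.2 equiv), imidazole, DMF, rt
Reagents that add atoms: tert-butyldimethylsilyl chloride, CC(C)(C)[Si](C)(C)Cl
Why: Imidazole-promoted O-silylation of both phenols; the bulky silyl ethers later block the positions next to oxygen.

**Step 2**
Reactants: 2 1,3-bis(TBSO)benzene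
Product: 4 3,5-bis(TBSO)phenol, via pinacol boronate 3 (not isolated)
Conditions: [Ir(OMe)(cod)]2 (1.5 mol%), dtbpy (3 mol%), B2pin2, THF, 80 °C; then KHSO5 (as 2KHSO5·KHSO4·K2SO4), acetone/H2O, rt, 10 min
Reagents that add atoms: bis(pinacolato)diboron, CC1(C)OB(OC1(C)C)B1OC(C)(C)C(C)(C)O1 (boron of intermediate 3 only); potassium peroxymonosulfate, [K+].[O-]S(=O)(=O)OO (the new phenol oxygen)
Why: Sterically controlled iridium-catalysed C–H borylation occurs only at C5, the one position with no ortho substituent, and one-pot C–B oxidation gives the phenol.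

**Step 3**
Reactants: 4 3,5-bis(TBSO)phenol; 5 acetyl chloride
Product: 7 1-[2-hydroxy-4,6-bis(TBSO)phenyl]ethanone, via magnesium phenoxide 6 (not isolated)
Conditions: EtMgBr (1.05 equiv), Et2O/toluene, 0 °C; then AcCl (1.0 equiv), toluene, 0 °C → rt
Reagents that add atoms: ethylmagnesium bromide, CC[Mg]Br (MgBr of intermediate 6 only)
Why: Magnesium-phenoxide-templated ortho C-acylation (chelation-directed Friedel–Crafts acylation); the para position lies between two TBSO groups and is shielded, and the two ortho positions are equivalent.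

**Step 4**
Reactants: 8 4-bromophenol
Product: 9 (4-bromophenoxy)(tert-butyl)dimethylsilane
Conditions: TBSCl, imidazole, DMF, rt
Reagents that add atoms: tert-butyldimethylsilyl chloride, CC(C)(C)[Si](C)(C)Cl
Why: Standard phenol silylation; 9 serves both as the aldehyde precursor and as the α-arylation partner.

**Step 5**
Reactants: 9 (4-bromophenoxy)(tert-butyl)dimethylsilane; 10 N,N-dimethylformamide
Product: 12 4-(TBSO)benzaldehyde, via aryllithium 11 (not isolated)
Conditions: n-BuLi, THF, −78 °C; DMF, −78 → 0 °C; H2O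
Reagents that add atoms: n-butyllithium, [Li]CCCC (lithium of intermediate 11 only)
Why: Bromine–lithium exchange followed by formylation with DMF (Bouveault aldehyde synthesis); the para-silyloxy aryllithium cannot undergo silyl migration.

**Step 6**
Reactants: 2 1,3-bis(TBSO)benzene
Product: 13 1-iodo-2,4-bis(TBSO)benzene
Conditions: NIS (1.0 equiv), TFA (5 mol%), MeCN, 0 °C → rt
Reagents that add atoms: N-iodosuccinimide, O=C1CCC(=O)N1I
Why: Electrophilic aromatic iodination at C4 (para to one TBSO, ortho to the other); C2 between the two silyl ethers is blocked.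

**Step 7**
Reactants: 13 1-iodo-2,4-bis(TBSO)benzene; 14 ethynylmagnesium bromide
Product: 16 1-ethynyl-2,4-bis(TBSO)benzene, via ethynylzinc bromide 15 (not isolated)
Conditions: ZnBr2, THF, 0 °C; then 13, Pd(PPh3)4 (5 mol%), THF, rt
Reagents that add atoms: zinc dibromide, Br[Zn]Br (zinc and bromide of intermediate 15 only)
Why: Negishi coupling of ethynylzinc bromide with the aryl iodide gives the terminal arylacetylene in one step without a base or fluoride that would touch the aryl silyl ethers.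

**Step 8**
Reactants: 12 4-(TBSO)benzaldehyde; 16 1-ethynyl-2,4-bis(TBSO)benzene
Product: 18 (1R)-1-[4-(TBSO)phenyl]-3-[2,4-bis(TBSO)phenyl]prop-2-yn-1-ol, via alkynylzinc 17 (not isolated)
Conditions: 16 (1.5 equiv, excess recovered), Et2Zn, toluene, reflux; then (S)-BINOL (20 mol%), Ti(OiPr)4 (50 mol%), Et2O, rt; then 12, rt; H2O
Reagents that add atoms: diethylzinc, CC[Zn]CC (ethylzinc of intermediate 17 only)
Why: BINOL–titanium-catalysed enantioselective alkynylzinc addition to the aromatic aldehyde sets the carbinol centre; (S)-BINOL is expected to give the (1R)-alcohol (sense inferred by analogy with BINOL–titanium alkylzinc additions, to be confirmed; (R)-BINOL is used if it proves opposite).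

**Step 9**
Reactants: 7 1-[2-hydroxy-4,6-bis(TBSO)phenyl]ethanone; 18 (1R)-1-[4-(TBSO)phenyl]-3-[2,4-bis(TBSO)phenyl]prop-2-yn-1-ol
Product: 19 1-[2-({(1S)-1-[4-(TBSO)phenyl]-3-[2,4-bis(TBSO)phenyl]prop-2-yn-1-yl}oxy)-4,6-bis(TBSO)phenyl]ethanone
Conditions: PPh3, DIAD, toluene, 0 °C → rt
Reagents that add atoms: none
Why: Mitsunobu etherification with the acidic ortho-acyl phenol proceeds by SN2 inversion at the propargylic carbon, giving the (1S)-ether that carries the future C2 configuration.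

**Step 10**
Reactants: 19 the (1S)-aryl propargyl ether
Product: 20 1-{(2R)-5,7-bis(TBSO)-2-[4-(TBSO)phenyl]-4-[2,4-bis(TBSO)phenyl]-2H-chromen-8-yl}ethanone
Conditions: Ph3PAuNTf2 (3 mol%), CH2Cl2, 0 °C → rt
Reagents that add atoms: none
Why: Gold-catalysed 6-endo-dig intramolecular hydroarylation (Friedel–Crafts-type alkenylation) by the only free ortho carbon of ring A closes the pyran ring without touching the C–O stereocentre; the descriptor changes from S to R only because the CIP ranks of aryl and the former alkynyl carbon swap.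

**Step 11**
Reactants: 20 the (2R)-8-acetyl-2H-chromene; 9 (4-bromophenoxy)(tert-butyl)dimethylsilane
Product: 21 1-{(2R)-5,7-bis(TBSO)-2-[4-(TBSO)phenyl]-4-[2,4-bis(TBSO)phenyl]-2H-chromen-8-yl}-2-[4-(TBSO)phenyl]ethanone
Conditions: Pd2(dba)3 (2 mol%), Xantphos (4.5 mol%), NaOtBu (1.3 equiv), THF, 45 °C
Reagents that add atoms: none
Why: Palladium-catalysed ketone α-arylation of the only enolisable position gives the deoxybenzoin; the mild temperature protects the C2 centre from electrocyclic ring opening.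

**Step 12**
Reactants: 21 the (2R)-deoxybenzoin chromene; 22 bis(dimethylamino)methane
Product: 23 1-{(2R)-5,7-bis(TBSO)-2-[4-(TBSO)phenyl]-4-[2,4-bis(TBSO)phenyl]-2H-chromen-8-yl}-2-[4-(TBSO)phenyl]prop-2-en-1-one
Conditions: Ac2O, THF, rt → 40 °C
Reagents that add atoms: none
Why: Mannich condensation of the benzylic ketone CH2 with the iminium made in situ, followed by elimination of the acetylated amine (α-methylenation), gives the 2-arylacryloyl group; both ortho oxygens are blocked, so no oxa-Michael closure can occur.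

**Step 13**
Reactants: 23 the (2R)-2,4-diaryl-2H-chromene enone
Product: 24 1-{(2R,3R)-3-[2,4-bis(TBSO)benzoyl]-4,6-bis(TBSO)-2-[4-(TBSO)phenyl]-2,3-dihydro-1-benzofuran-7-yl}-2-[4-(TBSO)phenyl]prop-2-en-1-one (2,3-trans)
Conditions: PhI(OH)OTs (1.1 equiv), CH2Cl2/MeOH/H2O (10:9:1), −20 → 0 °C; aq. NaHCO3
Reagents that add atoms: [hydroxy(tosyloxy)iodo]benzene, Cc1ccc(cc1)S(=O)(=O)OI(O)c1ccccc1 (supplies the ketone oxygen, relayed through the solvent)
Why: Proposed new method: the trivalent-iodine electrophile adds to C3 of the electron-rich 1,1-diaryl alkene from the face opposite the C2 aryl, solvent caps the doubly benzylic C4 cation, and with the C3–iodane bond pseudo-equatorial the antiperiplanar C4–C4a bond migrates to C3 with inversion as PhI leaves, so the pyran contracts to the furan, C4 becomes the aryl ketone and C3 is set trans to the untouched C2 (any cis epimer equilibrates to trans through the enol); the closest known reactions are the PhI(OH)OTs 1,2-aryl shift of 1,1-diarylalkenes to α-aryl ketones and the hypervalent-iodine ring contractions of 1,2-dihydronaphthalenes to indanes and of flavanones to 2-aryl-2,3-dihydrobenzofuran-3-carboxylates, not yet shown on 2,4-diaryl-2H-chromenes.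

**Step 14**
Reactants: 24 the (2R,3R)-hexa-TBS ether
Product: 25 1-[(2R,3R)-3-(2,4-dihydroxybenzoyl)-4,6-dihydroxy-2-(4-hydroxyphenyl)-2,3-dihydro-1-benzofuran-7-yl]-2-(4-hydroxyphenyl)prop-2-en-1-one (CNP0162111.1)
Conditions: HF·pyridine, pyridine/THF, 0 °C → rt
Reagents that add atoms: none
Why: Fluoride-mediated cleavage of the six aryl silyl ethers under buffered, non-basic conditions avoids phenoxide formation, which would trigger oxa-Michael closure onto the acryloyl group or enolisation at C3.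

**Compound list**
1 | resorcinol | Oc1cccc(O)c1 | starting material
2 | 1,3-bis(TBSO)benzene | CC(C)(C)[Si](C)(C)Oc1cccc(O[Si](C)(C)C(C)(C)C)c1 | intermediate
3 | 2-[3,5-bis(TBSO)phenyl]-4,4,5,5-tetramethyl-1,3,2-dioxaborolane | CC(C)(C)[Si](C)(C)Oc1cc(O[Si](C)(C)C(C)(C)C)cc(c1)B1OC(C)(C)C(C)(C)O1 | intermediate
4 | 3,5-bis(TBSO)phenol | Oc1cc(O[Si](C)(C)C(C)(C)C)cc(O[Si](C)(C)C(C)(C)C)c1 | intermediate
5 | acetyl chloride | CC(=O)Cl | starting material
6 | bromomagnesium 3,5-bis(TBSO)phenoxide | Br[Mg]Oc1cc(O[Si](C)(C)C(C)(C)C)cc(O[Si](C)(C)C(C)(C)C)c1 | intermediate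
7 | 1-[2-hydroxy-4,6-bis(TBSO)phenyl]ethanone | CC(=O)c1c(O)cc(O[Si](C)(C)C(C)(C)C)cc1O[Si](C)(C)C(C)(C)C | intermediate
8 | 4-bromophenol | Oc1ccc(Br)cc1 | starting material
9 | (4-bromophenoxy)(tert-butyl)dimethylsilane | CC(C)(C)[Si](C)(C)Oc1ccc(Br)cc1 | intermediate
10 | N,N-dimethylformamide | CN(C)C=O | starting material
11 | [4-(TBSO)phenyl]lithium | [Li]c1ccc(O[Si](C)(C)C(C)(C)C)cc1 | intermediate
12 | 4-(TBSO)benzaldehyde | O=Cc1ccc(O[Si](C)(C)C(C)(C)C)cc1 | intermediate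
13 | 1-iodo-2,4-bis(TBSO)benzene | Ic1ccc(O[Si](C)(C)C(C)(C)C)cc1O[Si](C)(C)C(C)(C)C | intermediate
14 | ethynylmagnesium bromide | C#C[Mg]Br | starting material
15 | ethynylzinc bromide | C#C[Zn]Br | intermediate
16 | 1-ethynyl-2,4-bis(TBSO)benzene | C#Cc1ccc(O[Si](C)(C)C(C)(C)C)cc1O[Si](C)(C)C(C)(C)C | intermediate
17 | ethyl{[2,4-bis(TBSO)phenyl]ethynyl}zinc | CC[Zn]C#Cc1ccc(O[Si](C)(C)C(C)(C)C)cc1O[Si](C)(C)C(C)(C)C | intermediate
18 | (1R)-1-[4-(TBSO)phenyl]-3-[2,4-bis(TBSO)phenyl]prop-2-yn-1-ol | O[C@H](c1ccc(O[Si](C)(C)C(C)(C)C)cc1)C#Cc1ccc(O[Si](C)(C)C(C)(C)C)cc1O[Si](C)(C)C(C)(C)C | intermediate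
19 | 1-[2-({(1S)-1-[4-(TBSO)phenyl]-3-[2,4-bis(TBSO)phenyl]prop-2-yn-1-yl}oxy)-4,6-bis(TBSO)phenyl]ethanone | CC(=O)c1c(O[C@@H](c2ccc(O[Si](C)(C)C(C)(C)C)cc2)C#Cc2ccc(O[Si](C)(C)C(C)(C)C)cc2O[Si](C)(C)C(C)(C)C)cc(O[Si](C)(C)C(C)(C)C)cc1O[Si](C)(C)C(C)(C)C | intermediate
20 | 1-{(2R)-5,7-bis(TBSO)-2-[4-(TBSO)phenyl]-4-[2,4-bis(TBSO)phenyl]-2H-chromen-8-yl}ethanone | CC(=O)c1c(O[Si](C)(C)C(C)(C)C)cc(O[Si](C)(C)C(C)(C)C)c2c1O[C@@H](c1ccc(O[Si](C)(C)C(C)(C)C)cc1)C=C2c1ccc(O[Si](C)(C)C(C)(C)C)cc1O[Si](C)(C)C(C)(C)C | intermediate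
21 | 1-{(2R)-5,7-bis(TBSO)-2-[4-(TBSO)phenyl]-4-[2,4-bis(TBSO)phenyl]-2H-chromen-8-yl}-2-[4-(TBSO)phenyl]ethanone | O=C(Cc1ccc(O[Si](C)(C)C(C)(C)C)cc1)c1c(O[Si](C)(C)C(C)(C)C)cc(O[Si](C)(C)C(C)(C)C)c2c1O[C@@H](c1ccc(O[Si](C)(C)C(C)(C)C)cc1)C=C2c1ccc(O[Si](C)(C)C(C)(C)C)cc1O[Si](C)(C)C(C)(C)C | intermediate
22 | bis(dimethylamino)methane | CN(C)CN(C)C | starting material
23 | 1-{(2R)-5,7-bis(TBSO)-2-[4-(TBSO)phenyl]-4-[2,4-bis(TBSO)phenyl]-2H-chromen-8-yl}-2-[4-(TBSO)phenyl]prop-2-en-1-one | C=C(C(=O)c1c(O[Si](C)(C)C(C)(C)C)cc(O[Si](C)(C)C(C)(C)C)c2c1O[C@@H](c1ccc(O[Si](C)(C)C(C)(C)C)cc1)C=C2c1ccc(O[Si](C)(C)C(C)(C)C)cc1O[Si](C)(C)C(C)(C)C)c1ccc(O[Si](C)(C)C(C)(C)C)cc1 | intermediate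
24 | 1-{(2R,3R)-3-[2,4-bis(TBSO)benzoyl]-4,6-bis(TBSO)-2-[4-(TBSO)phenyl]-2,3-dihydro-1-benzofuran-7-yl}-2-[4-(TBSO)phenyl]prop-2-en-1-one | C=C(C(=O)c1c(O[Si](C)(C)C(C)(C)C)cc(O[Si](C)(C)C(C)(C)C)c2c1O[C@@H](c1ccc(O[Si](C)(C)C(C)(C)C)cc1)[C@@H]2C(=O)c1ccc(O[Si](C)(C)C(C)(C)C)cc1O[Si](C)(C)C(C)(C)C)c1ccc(O[Si](C)(C)C(C)(C)C)cc1 | intermediate
25 | 1-[(2R,3R)-3-(2,4-dihydroxybenzoyl)-4,6-dihydroxy-2-(4-hydroxyphenyl)-2,3-dihydro-1-benzofuran-7-yl]-2-(4-hydroxyphenyl)prop-2-en-1-one | C=C(C(=O)c1c(O)cc(O)c2c1O[C@@H](c1ccc(O)cc1)[C@@H]2C(=O)c1ccc(O)cc1O)c1ccc(O)cc1 | target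

**Totals**
Total step count: 14.
Longest linear sequence: 10 steps (1 → 2 → 13 → 16 → 18 → 19 → 20 → 21 → 23 → 24 → 25; steps 1, 6, 7, 8, 9, 10, 11, 12, 13, 14).

**Three steps most likely to fail**

Step 13 (the proposed new ring contraction). Risks are competing migration of the C2 aryl, oxidation of the chromene to the flavylium ion, and acid-triggered ionisation of the C2–O bond. The fallback sets out from 23. NBS in THF/H2O at 0 °C opens the bromonium ion anti at the benzylic C4 and gives the bromohydrin 1-{(2S,3S,4S)-3-bromo-4-hydroxy-5,7-bis(TBSO)-2-[4-(TBSO)phenyl]-4-[2,4-bis(TBSO)phenyl]-3,4-dihydro-2H-chromen-8-yl}-2-[4-(TBSO)phenyl]prop-2-en-1-one F3 (bromine trans to the C2 aryl and anti to the hydroxyl). AgOTf with 2,6-lutidine in CH2Cl2 at −20 °C → rt then drives a halohydrin semipinacol rearrangement, the same C4a shift pushed by the tertiary hydroxyl, and the route is rejoined at 24. Both operations are known chemistry.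

Step 9 (Mitsunobu etherification). The phenol is hindered and hydrogen-bonded, and the alcohol is ionisable, so yield or enantiopurity may suffer. The fallback sets out from 12. Ethynylmagnesium bromide 14 followed by Ac2O in the same pot gives racemic 1-[4-(TBSO)phenyl]prop-2-yn-1-yl acetate F1. Copper-catalysed enantioselective propargylic etherification with phenol 7 [(CuOTf)2·C6H6, chiral Ph-pybox enantiomer chosen for the (1R) product, iPr2NEt, THF, 0 °C] then forms the C–O bond and the stereocentre together, giving 1-[2-({(1R)-1-[4-(TBSO)phenyl]prop-2-yn-1-yl}oxy)-4,6-bis(TBSO)phenyl]ethanone F2, which has the same spatial arrangement as 19. Sonogashira coupling with iodide 13 (PdCl2(PPh3)2, CuI, Et3N, THF, rt) rejoins the route at 19; compounds 16 and 18 are then not needed.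

Step 14 (global desilylation). The freed ortho phenol can add to the acryloyl group (isoflavanone formation) while fluoride is present. The fallback sets out from 24. Thiophenol with catalytic Et3N in CH2Cl2 at 0 °C masks the enone as the β-phenylthio ketone 1-{(2R,3R)-3-[2,4-bis(TBSO)benzoyl]-4,6-bis(TBSO)-2-[4-(TBSO)phenyl]-2,3-dihydro-1-benzofuran-7-yl}-2-[4-(TBSO)phenyl]-3-(phenylsulfanyl)propan-1-one F4 (epimers at the new α-carbon). HF·pyridine then gives the hexaphenol sulfide 1-[(2R,3R)-3-(2,4-dihydroxybenzoyl)-4,6-dihydroxy-2-(4-hydroxyphenyl)-2,3-dihydro-1-benzofuran-7-yl]-2-(4-hydroxyphenyl)-3-(phenylsulfanyl)propan-1-one F5. NaIO4 in MeOH/H2O at 0 °C gives the corresponding sulfoxide 1-[(2R,3R)-3-(2,4-dihydroxybenzoyl)-4,6-dihydroxy-2-(4-hydroxyphenyl)-2,3-dihydro-1-benzofuran-7-yl]-2-(4-hydroxyphenyl)-3-(phenylsulfinyl)propan-1-one F6, which is not isolated; warming in dioxane at 50 °C causes thermal syn-elimination under neutral, fluoride-free conditions and rejoins the route at 25.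

**Further compounds**
F1 | step 9 | racemic 1-[4-(TBSO)phenyl]prop-2-yn-1-yl acetate | CC(=O)OC(C#C)c1ccc(O[Si](C)(C)C(C)(C)C)cc1
F2 | step 9 | 1-[2-({(1R)-1-[4-(TBSO)phenyl]prop-2-yn-1-yl}oxy)-4,6-bis(TBSO)phenyl]ethanone | CC(=O)c1c(O[C@@H](c2ccc(O[Si](C)(C)C(C)(C)C)cc2)C#C)cc(O[Si](C)(C)C(C)(C)C)cc1O[Si](C)(C)C(C)(C)C
F3 | step 13 | 1-{(2S,3S,4S)-3-bromo-4-hydroxy-5,7-bis(TBSO)-2-[4-(TBSO)phenyl]-4-[2,4-bis(TBSO)phenyl]-3,4-dihydro-2H-chromen-8-yl}-2-[4-(TBSO)phenyl]prop-2-en-1-one | C=C(C(=O)c1c(O[Si](C)(C)C(C)(C)C)cc(O[Si](C)(C)C(C)(C)C)c2c1O[C@@H](c1ccc(O[Si](C)(C)C(C)(C)C)cc1)[C@H](Br)[C@]2(O)c1ccc(O[Si](C)(C)C(C)(C)C)cc1O[Si](C)(C)C(C)(C)C)c1ccc(O[Si](C)(C)C(C)(C)C)cc1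
F4 | step 14 | 1-{(2R,3R)-3-[2,4-bis(TBSO)benzoyl]-4,6-bis(TBSO)-2-[4-(TBSO)phenyl]-2,3-dihydro-1-benzofuran-7-yl}-2-[4-(TBSO)phenyl]-3-(phenylsulfanyl)propan-1-one | O=C(C(CSc1ccccc1)c1ccc(O[Si](C)(C)C(C)(C)C)cc1)c1c(O[Si](C)(C)C(C)(C)C)cc(O[Si](C)(C)C(C)(C)C)c2c1O[C@@H](c1ccc(O[Si](C)(C)C(C)(C)C)cc1)[C@@H]2C(=O)c1ccc(O[Si](C)(C)C(C)(C)C)cc1O[Si](C)(C)C(C)(C)C
F5 | step 14 | 1-[(2R,3R)-3-(2,4-dihydroxybenzoyl)-4,6-dihydroxy-2-(4-hydroxyphenyl)-2,3-dihydro-1-benzofuran-7-yl]-2-(4-hydroxyphenyl)-3-(phenylsulfanyl)propan-1-one | O=C(C(CSc1ccccc1)c1ccc(O)cc1)c1c(O)cc(O)c2c1O[C@@H](c1ccc(O)cc1)[C@@H]2C(=O)c1ccc(O)cc1O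
F6 | step 14 | 1-[(2R,3R)-3-(2,4-dihydroxybenzoyl)-4,6-dihydroxy-2-(4-hydroxyphenyl)-2,3-dihydro-1-benzofuran-7-yl]-2-(4-hydroxyphenyl)-3-(phenylsulfinyl)propan-1-one | O=C(C(CS(=O)c1ccccc1)c1ccc(O)cc1)c1c(O)cc(O)c2c1O[C@@H](c1ccc(O)cc1)[C@@H]2C(=O)c1ccc(O)cc1O
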